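The oxazinone ring is opened at the O2–C3 bond (ring numbering of pyrrolo[2,1-c][1,4]oxazin-1-one). The C3=C4 enol-ester double bond, which lies between the lactone oxygen O2 and the pyrrole nitrogen N5 and carries an electron-rich aryl group at C3, is treated as a masked alkyne: an N5-bound arylethynyl group next to the C1 carboxyl on C8a. In one operation Ph3PAuOTf (from Ph3PAuCl and AgOTf) makes the carboxyl oxygen add to C3, closing the six-membered ring and setting the C3=C4 bond. The precursor is 3,4-bis(4-methoxyphenyl)-1-[(4-methoxyphenyl)ethynyl]-1H-pyrrole-2-carboxylic acid, made from a desoxyanisoin-derived pyrrole ester by N-alkynylation and hydrolysis; BBr3 then frees the three phenols.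

Key step: step 6

Remark: atom labels are C1 (lactone carbonyl), O2, C3, C4, N5, C6, C7, C8, C8a. The target has no stereocentre. Compound 2 is drawn as the expected E isomer; the alkene geometry of the transient species 4 and 5 is undefined and irrelevant, since it is lost on pyrrole formation.
Remark: the glycine unit is introduced as its methyl ester so that the hydrolysis next to the N-alkynyl group can be run under mild conditions.

Step 1
Reactants: 1 desoxyanisoin [1,2-bis(4-methoxyphenyl)ethanone]
Product: 2 (E)-3-(dimethylamino)-1,2-bis(4-methoxyphenyl)prop-2-en-1-one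
Conditions: Me2NCH(OMe)2 (3 equiv), DMF, 100 °C
Reagents that add atoms: N,N-dimethylformamide dimethyl acetal, COC(OC)N(C)C
Why: Enaminone formation by condensation of the doubly activated benzylic CH2 group with the amide acetal is driven by loss of two molecules of methanol and should stop at the E-configured vinylogous amide.

Step 2
Reactants: 2 (E)-3-(dimethylamino)-1,2-bis(4-methoxyphenyl)prop-2-en-1-one; 3 glycine methyl ester hydrochloride
Product: 6 methyl 3,4-bis(4-methoxyphenyl)-1H-pyrrole-2-carboxylate, via chloropropeniminium dichlorophosphate 4 (not isolated), via N-(chloroallylidene)glycinate 5 (not isolated)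
Conditions: POCl3, CH2Cl2, 0 °C to rt, evaporate; then 3, NaH, DMF, 0 °C to 70 °C
Reagents that add atoms: none
Why: Vilsmeier–Haack-type O-activation of the vinylogous amide by POCl3 gives the 3-chloropropeniminium salt 4, the glycine nitrogen replaces dimethylamine at the iminium carbon to give azadiene 5, and the NaH-generated glycinate carbanion closes onto the chlorine-bearing carbon with loss of chloride and tautomerisation (condensation of a beta-chloroenal equivalent with an alpha-amino ester), which should place the aryl groups on C3 and C4 and leave C5 unsubstituted.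

Step 3
Reactants: 7 4-ethynylanisole
Product: 8 1-(bromoethynyl)-4-methoxybenzene
Conditions: NBS, AgNO3 (10 mol %), acetone, rt, dark
Reagents that add atoms: N-bromosuccinimide, O=C1CCC(=O)N1Br
Why: Electrophilic bromination of a terminal alkyne with NBS, in which AgNO3 activates the acetylenic C–H bond, is the standard preparation of 1-bromoalkynes and should leave the anisole ring untouched at room temperature.

Step 4
Reactants: 6 methyl 3,4-bis(4-methoxyphenyl)-1H-pyrrole-2-carboxylate; 8 1-(bromoethynyl)-4-methoxybenzene (1.3 equiv)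
Product: 9 methyl 3,4-bis(4-methoxyphenyl)-1-[(4-methoxyphenyl)ethynyl]-1H-pyrrole-2-carboxylate
Conditions: CuSO4·5H2O (20 mol %), 1,10-phenanthroline (40 mol %), K3PO4 (2 equiv), toluene, 85 °C
Reagents that add atoms: none
Why: Copper-catalysed C(sp)–N cross-coupling of a 1-bromoalkyne with an acidified NH (the amidative coupling used for ynamides and N-alkynyl azoles) should work here because the 2-ester makes the pyrrole NH acidic enough for K3PO4 and nitrogen is the only site that can be metalated and coupled.

Step 5
Reactants: 9 methyl 3,4-bis(4-methoxyphenyl)-1-[(4-methoxyphenyl)ethynyl]-1H-pyrrole-2-carboxylate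
Product: 11 3,4-bis(4-methoxyphenyl)-1-[(4-methoxyphenyl)ethynyl]-1H-pyrrole-2-carboxylic acid, via lithium carboxylate 10 (not isolated)
Conditions: LiOH·H2O (3 equiv), THF/H2O, 45 °C; then 0.5 M HCl to pH 4, 0 °C
Reagents that add atoms: lithium hydroxide (used as LiOH·H2O), [Li+].[OH-]
Why: Saponification of the methyl ester by hydroxide (acyl–oxygen cleavage) in an acid-free medium should spare the N-alkynyl group, which tolerates aqueous base far better than acid, and brief cold acidification to pH 4 should release acid 11 for immediate use.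

Step 6
Reactants: 11 3,4-bis(4-methoxyphenyl)-1-[(4-methoxyphenyl)ethynyl]-1H-pyrrole-2-carboxylic acid
Product: 13 3,7,8-tris(4-methoxyphenyl)-1H-pyrrolo[2,1-c][1,4]oxazin-1-one, via 4-(Ph3PAu) lactone 12 (not isolated)
Conditions: Ph3PAuCl (5 mol %), AgOTf (5 mol %), dry CH2Cl2, rt, dark
Reagents that add atoms: none
Why: Ph3PAuOTf, a cationic complex of monovalent gold formed in the flask, coordinates the C3≡C4 alkyne of 11 and slips towards C4 because the 4-methoxyphenyl group lets C3 take up the positive charge; the carboxyl oxygen then adds to C3 anti to gold to give the C4-aurated lactone 12, and the proton released from the carboxyl group cleaves the C4–Au bond to give 13 and return the catalyst. The closest known reaction type is the gold-catalysed cycloisomerisation of 2-alkynylbenzoic acids to isocoumarins, which has also been applied to N-alkynyl pyrrole and indole 2-carboxyl derivatives. The one ring formed, the oxazinone, closes in 6-endo-dig mode by making the O2–C3 bond, which is geometrically easy because carboxyl and alkyne sit on the neighbouring ring atoms C8a and N5. No stereocentre is created. The step needs 6-endo attack at C3 to win over 5-exo attack at C4: the anisyl group at C3, the weak donor power of the pyrrole nitrogen (its lone pair belongs to the aromatic sextet and is pulled towards the C1 carboxyl, so keteniminium character at C4 stays small) and the strain of the alternative 5-5-fused alkylidene oxazolone all favour C3.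

Step 7
Reactants: 13 3,7,8-tris(4-methoxyphenyl)-1H-pyrrolo[2,1-c][1,4]oxazin-1-one
Product: 15 3,7,8-tris(4-hydroxyphenyl)-1H-pyrrolo[2,1-c][1,4]oxazin-1-one, via tris(dibromoboryloxy) lactone 14 (not isolated)
Conditions: BBr3 (9 equiv), CH2Cl2, −78 °C to rt; then H2O, 0 °C
Reagents that add atoms: none
Why: Lewis-acid cleavage of aryl methyl ethers: BBr3 binds each methoxy oxygen, bromide removes the methyl group by SN2 to give the aryloxyborane 14, and water then frees the three phenols, while the weakly basic enol lactone should survive the low-temperature treatment.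

Compound list
1 | desoxyanisoin, 1,2-bis(4-methoxyphenyl)ethanone | COc1ccc(CC(=O)c2ccc(OC)cc2)cc1 | starting material
2 | (E)-3-(dimethylamino)-1,2-bis(4-methoxyphenyl)prop-2-en-1-one | CN(C)/C=C(\c1ccc(OC)cc1)C(=O)c1ccc(OC)cc1 | intermediate
3 | glycine methyl ester hydrochloride | Cl.NCC(=O)OC | starting material
4 | N-[3-chloro-2,3-bis(4-methoxyphenyl)prop-2-en-1-ylidene]-N-methylmethanaminium dichlorophosphate (formed in the flask, alkene geometry undefined) | C[N+](C)=CC(c1ccc(OC)cc1)=C(Cl)c1ccc(OC)cc1.[O-]P(=O)(Cl)Cl | intermediate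
5 | methyl N-[3-chloro-2,3-bis(4-methoxyphenyl)prop-2-en-1-ylidene]glycinate (formed in the flask, alkene and imine geometry undefined) | COC(=O)CN=CC(c1ccc(OC)cc1)=C(Cl)c1ccc(OC)cc1 | intermediate
6 | methyl 3,4-bis(4-methoxyphenyl)-1H-pyrrole-2-carboxylate | COC(=O)c1[nH]cc(-c2ccc(OC)cc2)c1-c1ccc(OC)cc1 | intermediate
7 | 4-ethynylanisole | COc1ccc(cc1)C#C | starting material
8 | 1-(bromoethynyl)-4-methoxybenzene | COc1ccc(cc1)C#CBr | intermediate
9 | methyl 3,4-bis(4-methoxyphenyl)-1-[(4-methoxyphenyl)ethynyl]-1H-pyrrole-2-carboxylate | COC(=O)c1c(-c2ccc(OC)cc2)c(-c2ccc(OC)cc2)cn1C#Cc1ccc(OC)cc1 | intermediate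
10 | lithium 3,4-bis(4-methoxyphenyl)-1-[(4-methoxyphenyl)ethynyl]-1H-pyrrole-2-carboxylate (formed in the flask) | [Li+].[O-]C(=O)c1c(-c2ccc(OC)cc2)c(-c2ccc(OC)cc2)cn1C#Cc1ccc(OC)cc1 | intermediate
11 | 3,4-bis(4-methoxyphenyl)-1-[(4-methoxyphenyl)ethynyl]-1H-pyrrole-2-carboxylic acid | OC(=O)c1c(-c2ccc(OC)cc2)c(-c2ccc(OC)cc2)cn1C#Cc1ccc(OC)cc1 | intermediate
12 | [3,7,8-tris(4-methoxyphenyl)-1-oxo-1H-pyrrolo[2,1-c][1,4]oxazin-4-yl](triphenylphosphine)gold (formed in the flask) | COc1ccc(cc1)-c1oc(=O)c2c(-c3ccc(OC)cc3)c(-c3ccc(OC)cc3)cn2c1[Au-][P+](c1ccccc1)(c1ccccc1)c1ccccc1 | intermediate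
13 | 3,7,8-tris(4-methoxyphenyl)-1H-pyrrolo[2,1-c][1,4]oxazin-1-one | COc1ccc(cc1)-c1cn2cc(-c3ccc(OC)cc3)c(-c3ccc(OC)cc3)c2c(=O)o1 | intermediate
14 | 3,7,8-tris[4-(dibromoboryloxy)phenyl]-1H-pyrrolo[2,1-c][1,4]oxazin-1-one (formed in the flask) | O=c1oc(-c2ccc(OB(Br)Br)cc2)cn2cc(-c3ccc(OB(Br)Br)cc3)c(-c3ccc(OB(Br)Br)cc3)c12 | intermediate
15 | 3,7,8-tris(4-hydroxyphenyl)-1H-pyrrolo[2,1-c][1,4]oxazin-1-one | O=c1oc(-c2ccc(O)cc2)cn2cc(-c3ccc(O)cc3)c(-c3ccc(O)cc3)c12 | target

Total step count: 7
Longest linear sequence: 6 steps (steps 1, 2, 4, 5, 6 and 7 from desoxyanisoin); step 3 is a one-step side branch.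

Steps most likely to fail

Step 6. The oxyauration may lose regiocontrol, with the carboxyl oxygen attacking C4 in 5-exo mode, or the activated ynamine-type alkyne may be hydrated by adventitious water. The fallback builds the ring without an alkyne. It sets out from 6: N-alkylation with 2-bromo-1-(4-methoxyphenyl)ethanone (K2CO3, DMF, rt) should give methyl 1-[2-(4-methoxyphenyl)-2-oxoethyl]-3,4-bis(4-methoxyphenyl)-1H-pyrrole-2-carboxylate F1. Saponification (KOH, EtOH/H2O, reflux) should give 1-[2-(4-methoxyphenyl)-2-oxoethyl]-3,4-bis(4-methoxyphenyl)-1H-pyrrole-2-carboxylic acid F2. Cyclodehydration of this keto acid through its mixed anhydride (Ac2O, NaOAc, 120 °C; enol lactonisation) should close the O2–C3 bond, and the sequence rejoins the route at 13.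

Step 4. Reductive homocoupling and decomposition of the electron-rich bromoalkyne may outrun C–N bond formation at the flanked, weakly nucleophilic pyrrole nitrogen. The fallback makes the alkyne on nitrogen from a stable vinyl dibromide. 4-Methoxybenzaldehyde is converted by the first stage of the Corey–Fuchs sequence (CBr4, PPh3, CH2Cl2, 0 °C) into 1-(2,2-dibromoethenyl)-4-methoxybenzene F3. This is coupled with 6 (CuI, N,N'-dimethylethylenediamine, Cs2CO3, dioxane, 70 °C): C–N coupling at the vinylic bromide followed by base-induced loss of HBr should give the N-alkynyl pyrrole. The fallback sets out from 6 and comes back at 9.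

Step 5. Hydroxide may add to the N-alkynyl unit, with cleavage of the N–C(sp) bond, or hydrolysis of the flanked ester may stall. The fallback avoids hydrolysis and the free acid. It sets out from 9: I2 in CH2Cl2 at rt should induce 6-endo-dig closure by the ester carbonyl oxygen, the methyl group leaving as iodomethane, to give 4-iodo-3,7,8-tris(4-methoxyphenyl)-1H-pyrrolo[2,1-c][1,4]oxazin-1-one F4. Hydrodeiodination (Pd(PPh3)4, HCO2Na, DMF, 80 °C) should then remove the iodine, and the sequence comes back to the route at 13.

Further compounds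
F1 | step 6 | methyl 1-[2-(4-methoxyphenyl)-2-oxoethyl]-3,4-bis(4-methoxyphenyl)-1H-pyrrole-2-carboxylate | COC(=O)c1c(-c2ccc(OC)cc2)c(-c2ccc(OC)cc2)cn1CC(=O)c1ccc(OC)cc1
F2 | step 6 | 1-[2-(4-methoxyphenyl)-2-oxoethyl]-3,4-bis(4-methoxyphenyl)-1H-pyrrole-2-carboxylic acid | OC(=O)c1c(-c2ccc(OC)cc2)c(-c2ccc(OC)cc2)cn1CC(=O)c1ccc(OC)cc1
F3 | step 4 | 1-(2,2-dibromoethenyl)-4-methoxybenzene | COc1ccc(C=C(Br)Br)cc1
F4 | step 5 | 4-iodo-3,7,8-tris(4-methoxyphenyl)-1H-pyrrolo[2,1-c][1,4]oxazin-1-one | COc1ccc(cc1)-c1oc(=O)c2c(-c3ccc(OC)cc3)c(-c3ccc(OC)cc3)cn2c1I
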